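**Strategy.** The A ring of the target (C4a, C5–C8, C8a) carries five oxygens and one carbon. It is therefore 2,3,5-trimethoxy-1,4-benzoquinone in disguise: the single C–H becomes C4a and the two carbonyl oxygens become O1 and the C6 oxygen. Everything rests on the C4–C4a bond. A photochemical acyl-radical acylation (photo-Friedel–Crafts) of that quinone by an arylpropynal joins two carbons that are both electrophilic in polar chemistry. The resulting ortho-hydroxyaryl ynone closes the γ-pyrone ring (O1–C2) in the same flask. Both precursors, the quinone and 3-[2,4,5-trimethoxy-3-(pivaloyloxy)phenyl]prop-2-ynal, come from 2,3,6-trimethoxyphenol.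

Key step: step 7

Remark on the chemistry: the target is a planar, achiral flavone without any stereocentre, so no stereocontrol is required and all structures are drawn without stereodescriptors.

**Route**

Step 1
Reactants: 1 1,2,4-trimethoxybenzene
Product: 4 2,3,6-trimethoxyphenol, via aryllithium 2 (not isolated), via dimethyl arylboronate 3 (not isolated)
Conditions: n-BuLi (1.1 equiv), THF, 0 °C → rt; B(OMe)3, −78 °C → rt; AcOH, 30% aq. H2O2, 0 °C → rt
Reagents that add atoms: n-butyllithium, [Li]CCCC (Li of 2); trimethyl borate, COB(OC)OC (B(OMe)2 of 3); hydrogen peroxide, OO (phenol oxygen of 4)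
Why: Directed ortho-metalation removes the C3 proton flanked by two methoxy groups, and borylation followed by peroxide oxidation (1,2-aryl shift from boron to oxygen) should turn the C–Li bond into the C–OH bond.

Step 2
Reactants: 4 2,3,6-trimethoxyphenol
Product: 5 2,3,5-trimethoxy-1,4-benzoquinone
Conditions: Co(salen) (salcomine, 5 mol %), O2 (1 atm), DMF, rt
Reagents that add atoms: dioxygen, O=O
Why: Cobalt–salen-catalysed aerobic phenol oxidation should convert this 2,6-dialkoxyphenol, whose para position is its only free conjugated site, into the p-quinone.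

Step 3
Reactants: 4 2,3,6-trimethoxyphenol
Product: 6 2,3,6-trimethoxyphenyl pivalate
Conditions: PivCl, Et3N, DMAP (cat.), CH2Cl2, 0 °C → rt
Reagents that add atoms: pivaloyl chloride, CC(C)(C)C(Cl)=O
Why: DMAP-catalysed O-acylation should give the ester, which turns the strongest donor of the ring into a weak one for step 4 and masks the phenol until the last step.

Step 4
Reactants: 6 2,3,6-trimethoxyphenyl pivalate
Product: 7 3-iodo-2,5,6-trimethoxyphenyl pivalate
Conditions: NIS (1.05 equiv), TFA (0.3 equiv), MeCN, 0 °C → rt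
Reagents that add atoms: N-iodosuccinimide, O=C1CCC(=O)N1I
Why: Electrophilic aromatic iodination should occur at C5, ortho to one methoxy group and para to another, in preference to C4, which is para to the weakly donating acyloxy group; this is the reversal of site selectivity known for guaiacol esters versus guaiacol.

Step 5
Reactants: 7 3-iodo-2,5,6-trimethoxyphenyl pivalate; 8 3,3-diethoxyprop-1-yne
Product: 9 3-(3,3-diethoxyprop-1-yn-1-yl)-2,5,6-trimethoxyphenyl pivalate
Conditions: PdCl2(PPh3)2 (3 mol %), CuI (5 mol %), Et3N, THF, 50 °C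
Reagents that add atoms: none
Why: Sonogashira coupling of an aryl iodide with a terminal alkyne should proceed normally, the pivalate and the acetal being inert to the amine base.

Step 6
Reactants: 9 3-(3,3-diethoxyprop-1-yn-1-yl)-2,5,6-trimethoxyphenyl pivalate
Product: 10 3-[2,4,5-trimethoxy-3-(pivaloyloxy)phenyl]prop-2-ynal
Conditions: TFA, H2O, CH2Cl2, 0 °C → rt
Reagents that add atoms: water, O
Why: Acid-catalysed acetal hydrolysis should release the conjugated ynal, the aryl pivalate being stable to aqueous acid at room temperature.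

Step 7
Reactants: 5 2,3,5-trimethoxy-1,4-benzoquinone; 10 3-[2,4,5-trimethoxy-3-(pivaloyloxy)phenyl]prop-2-ynal
Product: 12 6-hydroxy-5,7,8-trimethoxy-2-[2,4,5-trimethoxy-3-(pivaloyloxy)phenyl]-4H-chromen-4-one, via acylhydroquinone ynone 11 (not isolated)
Conditions: 5 (1.5 equiv), hν (427 nm LEDs), degassed PhCF3, 20 °C, Ar; then TfOH (0.3 equiv), 0 °C → rt
Reagents that add atoms: none
Why: Selective excitation of quinone 5 (10 should be transparent at 427 nm) gives its triplet, which abstracts the formyl hydrogen of 10; the nucleophilic alkynoyl σ-radical then bonds to the one ring carbon of the quinone/semiquinone that bears hydrogen, and enolisation delivers acylhydroquinone 11, so that the formyl carbon (C4) and the enedione carbon (C4a), both electrophiles in polar chemistry, are joined. The closest known reaction type is the photo-Friedel–Crafts (Klinger–Kolbe) acylation of benzo- and naphthoquinones with aldehydes, conjugated aldehydes included. Acid then closes the γ-pyrone ring by 6-endo-dig oxa-Michael addition of the hydroxyl ortho to the acyl group onto the ynone β-carbon (O1–C2), while the other hydroquinone hydroxyl remains as 6-OH. No stereocentre is formed. The step needs site selectivity on the quinone, secured by its single C–H; chemoselective hydrogen abstraction, secured by the weak formyl C–H bond and by an alkynoyl radical that has no useful decarbonylation path; and 6-endo over 5-exo (aurone) closure, secured by the electron-rich aryl group, which stabilises positive charge at the β-carbon under TfOH.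

Step 8
Reactants: 12 6-hydroxy-5,7,8-trimethoxy-2-[2,4,5-trimethoxy-3-(pivaloyloxy)phenyl]-4H-chromen-4-one
Product: 13 5,6,7,8-tetramethoxy-2-[2,4,5-trimethoxy-3-(pivaloyloxy)phenyl]-4H-chromen-4-one
Conditions: MeI, K2CO3, acetone, reflux
Reagents that add atoms: iodomethane, CI
Why: Williamson O-methylation should alkylate the only free phenol (6-OH), anhydrous carbonate in acetone leaving the hindered aryl pivalate intact.

Step 9
Reactants: 13 5,6,7,8-tetramethoxy-2-[2,4,5-trimethoxy-3-(pivaloyloxy)phenyl]-4H-chromen-4-one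
Product: 15 agehoustin C, via sodium phenolate 14 (not isolated)
Conditions: NaOMe (1.2 equiv), MeOH–THF, rt; then AcOH
Reagents that add atoms: sodium methoxide, [Na+].[O-]C (Na of 14; 15 gains only hydrogen)
Why: Zemplén-type transesterification should cleave the aryl ester as methyl pivalate, the methyl ethers and the γ-pyrone being untouched by methoxide at room temperature.

**Compound list**

1 | 1,2,4-trimethoxybenzene | COc1ccc(OC)c(OC)c1 | starting material
2 | (2,3,6-trimethoxyphenyl)lithium | [Li]c1c(OC)ccc(OC)c1OC | intermediate (not isolated)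
3 | dimethyl (2,3,6-trimethoxyphenyl)boronate | COB(OC)c1c(OC)ccc(OC)c1OC | intermediate (not isolated)
4 | 2,3,6-trimethoxyphenol | Oc1c(OC)ccc(OC)c1OC | intermediate
5 | 2,3,5-trimethoxy-1,4-benzoquinone | COC1=CC(=O)C(OC)=C(OC)C1=O | intermediate
6 | 2,3,6-trimethoxyphenyl pivalate | CC(C)(C)C(=O)Oc1c(OC)ccc(OC)c1OC | intermediate
7 | 3-iodo-2,5,6-trimethoxyphenyl pivalate | CC(C)(C)C(=O)Oc1c(OC)c(I)cc(OC)c1OC | intermediate
8 | 3,3-diethoxyprop-1-yne | CCOC(OCC)C#C | starting material
9 | 3-(3,3-diethoxyprop-1-yn-1-yl)-2,5,6-trimethoxyphenyl pivalate | CCOC(OCC)C#Cc1cc(OC)c(OC)c(OC(=O)C(C)(C)C)c1OC | intermediate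
10 | 3-[2,4,5-trimethoxy-3-(pivaloyloxy)phenyl]prop-2-ynal | O=CC#Cc1cc(OC)c(OC)c(OC(=O)C(C)(C)C)c1OC | intermediate
11 | 1-(2,5-dihydroxy-3,4,6-trimethoxyphenyl)-3-[2,4,5-trimethoxy-3-(pivaloyloxy)phenyl]prop-2-yn-1-one | COc1c(O)c(OC)c(OC)c(O)c1C(=O)C#Cc1cc(OC)c(OC)c(OC(=O)C(C)(C)C)c1OC | intermediate (not isolated)
12 | 6-hydroxy-5,7,8-trimethoxy-2-[2,4,5-trimethoxy-3-(pivaloyloxy)phenyl]-4H-chromen-4-one | COc1cc(-c2cc(=O)c3c(OC)c(O)c(OC)c(OC)c3o2)c(OC)c(OC(=O)C(C)(C)C)c1OC | intermediate
13 | 5,6,7,8-tetramethoxy-2-[2,4,5-trimethoxy-3-(pivaloyloxy)phenyl]-4H-chromen-4-one | COc1cc(-c2cc(=O)c3c(OC)c(OC)c(OC)c(OC)c3o2)c(OC)c(OC(=O)C(C)(C)C)c1OC | intermediate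
14 | sodium 2,3,6-trimethoxy-5-(5,6,7,8-tetramethoxy-4-oxo-4H-chromen-2-yl)phenolate | COc1cc(-c2cc(=O)c3c(OC)c(OC)c(OC)c(OC)c3o2)c(OC)c([O-])c1OC.[Na+] | intermediate (not isolated)
15 | agehoustin C, 2-(3-hydroxy-2,4,5-trimethoxyphenyl)-5,6,7,8-tetramethoxy-4H-chromen-4-one | COc1cc(-c2cc(=O)c3c(OC)c(OC)c(OC)c(OC)c3o2)c(OC)c(O)c1OC | target

**Step count and risks**

Total step count: 9. Longest linear sequence: 8 steps (steps 1, 3, 4, 5, 6, 7, 8, 9); step 2 is the side branch to the quinone.

Steps most likely to fail: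

1. Step 7. The excited quinone may be quenched by electron transfer from the electron-rich arylalkyne, may add across the triple bond (oxetene formation), or may be acylated at oxygen instead of carbon. The fallback replaces the radical C–C bond formation by a polar one; it sets out from 5 and 10 and comes back to the route at 12. Reduction of 5 with Na2S2O4 (EtOAc/H2O) should give 2,3,5-trimethoxybenzene-1,4-diol F1. MOMCl/i-Pr2NEt should give 1,2,4-trimethoxy-3,6-bis(methoxymethoxy)benzene F2. Ortho-lithiation at its single aryl C–H (n-BuLi, THF, 0 °C) should give [2,5-bis(methoxymethoxy)-3,4,6-trimethoxyphenyl]lithium F3. Addition of this at −78 °C to the formyl group of 10 should give racemic 1-[2,5-bis(methoxymethoxy)-3,4,6-trimethoxyphenyl]-3-[2,4,5-trimethoxy-3-(pivaloyloxy)phenyl]prop-2-yn-1-ol F4. MnO2 (CH2Cl2) should oxidise this to 1-[2,5-bis(methoxymethoxy)-3,4,6-trimethoxyphenyl]-3-[2,4,5-trimethoxy-3-(pivaloyloxy)phenyl]prop-2-yn-1-one F5. HCl in MeOH should then remove both MOM groups (giving 11 in the flask) and close the pyrone to 12.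

2. Step 4. The iodination may lack site selectivity, with attack at C4 (para to the acyloxy group) competing with attack at C5. The fallback uses a formyl group as a meta-directing placeholder for the phenol oxygen; it sets out from 1 and comes back at 7. Aryllithium 2, made as in step 1, is quenched with DMF to give 2,3,6-trimethoxybenzaldehyde F6. NIS/TFA should then iodinate only the position meta to the formyl group and ortho/para to two methoxy groups, giving 3-iodo-2,5,6-trimethoxybenzaldehyde F7. Baeyer–Villiger oxidation (mCPBA, CH2Cl2) should give 3-iodo-2,5,6-trimethoxyphenyl formate F8. K2CO3/MeOH should give 3-iodo-2,5,6-trimethoxyphenol F9, and pivaloylation as in step 3 gives 7.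

3. Step 6. The push–pull ynal may be hydrated at the triple bond or oligomerise under the acidic conditions that release it. The fallback reaches the aldehyde by oxidation instead of hydrolysis; it sets out from 7 and comes back at 10. Sonogashira coupling of 7 with propargyl alcohol (PdCl2(PPh3)2, CuI, Et3N) should give 3-(3-hydroxyprop-1-yn-1-yl)-2,5,6-trimethoxyphenyl pivalate F10, which MnO2 (CH2Cl2, rt) should oxidise to 10 under neutral conditions.

Further compounds
F1 | step 7 | 2,3,5-trimethoxybenzene-1,4-diol | COc1cc(O)c(OC)c(OC)c1O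
F2 | step 7 | 1,2,4-trimethoxy-3,6-bis(methoxymethoxy)benzene | COc1cc(OCOC)c(OC)c(OC)c1OCOC
F3 | step 7 | [2,5-bis(methoxymethoxy)-3,4,6-trimethoxyphenyl]lithium | [Li]c1c(OC)c(OCOC)c(OC)c(OC)c1OCOC
F4 | step 7 | rac-1-[2,5-bis(methoxymethoxy)-3,4,6-trimethoxyphenyl]-3-[2,4,5-trimethoxy-3-(pivaloyloxy)phenyl]prop-2-yn-1-ol | COc1c(C(O)C#Cc2cc(OC)c(OC)c(OC(=O)C(C)(C)C)c2OC)c(OCOC)c(OC)c(OC)c1OCOC
F5 | step 7 | 1-[2,5-bis(methoxymethoxy)-3,4,6-trimethoxyphenyl]-3-[2,4,5-trimethoxy-3-(pivaloyloxy)phenyl]prop-2-yn-1-one | COc1c(C(=O)C#Cc2cc(OC)c(OC)c(OC(=O)C(C)(C)C)c2OC)c(OCOC)c(OC)c(OC)c1OCOC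
F6 | step 4 | 2,3,6-trimethoxybenzaldehyde | O=Cc1c(OC)ccc(OC)c1OC
F7 | step 4 | 3-iodo-2,5,6-trimethoxybenzaldehyde | O=Cc1c(OC)c(I)cc(OC)c1OC
F8 | step 4 | 3-iodo-2,5,6-trimethoxyphenyl formate | O=COc1c(OC)c(I)cc(OC)c1OC
F9 | step 4 | 3-iodo-2,5,6-trimethoxyphenol | Oc1c(OC)c(I)cc(OC)c1OC
F10 | step 6 | 3-(3-hydroxyprop-1-yn-1-yl)-2,5,6-trimethoxyphenyl pivalate | OCC#Cc1cc(OC)c(OC)c(OC(=O)C(C)(C)C)c1OC
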